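4 questions stand on two flasks, birch and elm, and you have the earlier runs green and grey to answer them with.

| setting | green | grey | birch | elm |
|---|---|---|---|---|
| starting complex | 0.10 M | 0.10 M | 0.10 M | 0.10 M |
| incoming ligand | 0.79 equiv | 2.2 equiv | 1.00 equiv | 3.00 equiv |
| remark | run made earlier | run made earlier |  |  |
| time |  |  | 4.0 h | 4.0 h |

| run | time / h | complex with one exchanged / % | starting complex / % |
|---|---|---|---|
| green | 0.250 | 70.1 | 26.8 |
| green | 0.833 | 71.0 | 25.9 |
| green | 1.33 | 69.8 | 26.2 |
| green | 2.00 | 68.3 | 26.9 |
| green | 3.00 | 67.0 | 27.7 |
| green | 4.00 | 65.1 | 29.1 |
| grey | 0.333 | 57.8 | 1.5 |
| grey | 0.500 | 53.9 | 1.1 |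
| grey | 0.833 | 47.3 | 1.6 |
| grey | 1.33 | 39.9 | 0.9 |
| grey | 2.50 | 28.0 | 0.5 |
| grey | 4.00 | 18.6 | 0.1 |

(each reading ± 0.3 percentage points)

- which of the two there is more of at the end, birch (over-reaction product / complex with one exchanged)
- which of the two there is more of at the end, elm (over-reaction product / complex with one exchanged)
- how much complex with one exchanged is there at the end, in percent of the starting complex charged: birch
- how much complex with one exchanged is there at the end, in percent of the starting complex charged: elm

- the analysis behind the earlier runs scatters by 0.3 percentage points, standard deviation

In grey, starting complex is down to 1.5 % at the first reading, while complex with one exchanged falls from 57.8 % to 18.6 %. I read this as complex with one exchanged taking a further incoming ligand to become over-reaction product. Let B be its fraction of the complex charged, and f the free incoming ligand in equivalents. While starting complex stays that small, each such step removes one B and one ligand, so the difference stays frozen: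

f − B = a, where a = equivalents charged − 2

For grey, a is 0.200. If the loss of B goes as κ·f·B, the logarithm ln[(a + B)/B] climbs in a straight line with slope aκ. Its first and last readings give:

κ = 0.590 /h

Call κ the drain constant: the fraction of B lost per hour for each equivalent of free ligand.

The bench rule for elm is pseudo-first-order: freeze f, and B decays with time constant 1/(κf). Elm's a is 1.00, and you get 0.847 h with f frozen at its start and 1.69 h with f frozen at its end. After 4.0 h these leave 0.889 % and 9.43 % of B. That spread is the border of the rule: the two frozen values of f differ by a factor of 2.00. So you let f move, start the line from the whole charge, and my figure for elm is: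

B = 4.95 %

For birch, a is −1.00, and the line assumes ligand left over from the first exchange, so I give no figure there.

The forecast says complex with one exchanged at 69 % for birch, and over-reaction product for elm with 3.6 % of complex with one exchanged: “the integrated rate law gives B ≈ 3.6%”. My elm figure is higher.

Birch ends with 68.1 % of complex with one exchanged against 12.5 % of over-reaction product. Elm ends with 5.45 % of complex with one exchanged against 90.4 % of over-reaction product, and beside them in elm stands 4.06 % of complex with two exchanged, a species outside the columns of both runs.

    starting complex + incoming ligand ⇌ leaving ligand + complex with one exchanged (K = 99.2, k = 10.1 /M/min)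
    complex with one exchanged + incoming ligand ⇌ leaving ligand + complex with two exchanged (K = 0.724, k = 4.56 /M/min)
    complex with one exchanged + incoming ligand → over-reaction product (k = 0.144 /M/min)

At 2.00 h, κ gives elm 18.1 % against 15.8 % in the flask. The forecast's choice for birch does not hold in a neighbour of birch with 1.70 equiv of incoming ligand, where a is −0.300. There over-reaction product, at 53.4 %, exceeds complex with one exchanged, which κ puts at 45.8 % and the flask holds at 39.7 %.

The earlier runs and the new flask stem from a simulated flask for an exercise, and the scatter is random.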